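(Its constants are those of an exercise; the result is computed.)

The easy step came first: substrate has two ways to go, and I asked which one pays.

    substrate + reagent → target, rate k1*[substrate]*[reagent]^1.5 (k1 = 2.6 L¹·⁵ mol⁻¹·⁵ h⁻¹)
    crystals ⇌ target, rate k2*(cs2 - [target]) while solid is left; crystals form when [target] > cs2 (cs2 = 16 mM, k2 = 37 h⁻¹)
    target ⇌ isomer of the product (K3 = 0.49, k3 = 0.12 h⁻¹)
    2 substrate → homo dimer (k4 = 1.0 L mol⁻¹ h⁻¹)
substrate 0.15 M; reagent 1.20 equiv; time 6.0 h
- percent here means substrate units held: one homo dimer counts as two
- what is said of target includes crystals
- where a step has two of a species, its rate is k times that concentration squared, and two are used at each turn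
- crystals is a solid; its amount is given per volume of the solution
- run time (flask): 6.0 h
- target and crystals together at 6.0 h, in percent of the substrate charged
- concentration of target in solution at 6.0 h, in percent of saturation

Who took the substrate? With reagent held at its charge, the step to target was pseudo-first-order in substrate, with constant κ = 0.199 h⁻¹. I called g = 1.51 the dimer pull: the rate at which substrate goes to homo dimer over the rate at which it goes to target. At the charge the dimer led, but at fixed c(reagent) the pull falls with c(substrate). Integrating both losses gave the part reaching target as ln(1 + g(1 − exp(−κt)))/g, here 47.6%.

That much target would take reagent down, so I went round again. Reagent midway between its charge and what that answer left gave κ = 0.143 h⁻¹, g = 2.10, and 37.7% made.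

Where did it stand? The 56.5 mM made is more than the solubility of 16 mM, so I expected crystals. I took the excess over saturation as the making rate over the dissolution coefficient, at the charged rate 0.805 mM, so I put sat below 105%. Against saturated solution the isomer of the product reaches 5.23% of the charge. Taking that whole, I committed to y = 32.4%.

The forecast said y = 34.6% (32.5% to 36.5%), above my figure, and sat = 100.5% (100% to 101.5%), since the “fast crystal exchange holds it only a hair above saturation”.

The simulation gave y = 34.7% and sat = 100%. In this flask the pull, from the amounts at 6.00 h, had fallen to 0.543. In the neighbour flask, the same flask with 4.80 equiv of reagent, the pull started at 0.189, which with reagent held at its charge gave 91.6% made, and 86.4% after the same isomer share. The neighbour flask gave y = 86.6%, with 4.08% as isomer of the product.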